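**Retrosynthetic overview**
- 13 ⇒ 4 + 10 in the last step: C11–C12 is cut into the C8–C9–C11 allyl cation (stored as the exocyclic 9(11)-ene 8-formate 4) and the ε-carbon of a 2,4-pentadienylsilane (C12=C13–C14=C15–C16–Si, acid 10).
- Enabling feature: C11–C12 is the central σ-bond of the 1,5-diene C8=C9–C11–C12–C13=C14, flanked by the tetrasubstituted ring-B alkene and the C13=C14–C15=C16 diene, so each half can be carried as its transposed, easier allyl isomer.
- 4 ⇐ (+)-sclareolide 1 by lactol formation, alkoxy-radical excision of the lactone carbonyl carbon and dehydroiodination; rings A/B and C5/C10 come intact from 1, and no ring is formed in the route.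
- 10 ⇐ trienoate 7 by catalytic enantioselective 1,4-silyl transfer, anti-methylation (sets C17) and saponification; 7 ⇐ methacrolein 5 + phosphonocrotonate 6.

Key step: step 8

Remark on the chemistry: locants follow drimane/labdane usage (C1–C10 decalin, C8=C9 ring alkene, C11 on C9, C12, C13(Me)=C14, C15=C16, C17(H)(Me), C18 = CO2H). Commercial 6 is taken as its (E)-isomer. The ligand antipode in step 5 is the one that gives (3S)-8, to be confirmed by correlation before scale-up.

**Step 1**
Reactants: 1 (+)-sclareolide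
Product: 2 sclareolide lactol, (3aR,5aS,9aS,9bR)-3a,6,6,9a-tetramethyldodecahydronaphtho[2,1-b]furan-2-ol (anomer mixture)
Conditions: DIBAL-H (1.1 equiv), CH2Cl2, −78 °C; Rochelle salt
Reagents that add atoms: none
Why: Partial lactone reduction with DIBAL-H should stop at the lactol because the aluminium hemiacetal is stable at −78 °C until work-up, and none of the four stereocentres is touched.

**Step 2**
Reactants: 2 sclareolide lactol
Product: 3 [(1R,2R,4aS,8aS)-1-(iodomethyl)-2,5,5,8a-tetramethyldecahydronaphthalen-2-yl] formate (8α-formyloxy-11-iododrimane)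
Conditions: PhI(OAc)2 (1.3 equiv), I2 (1.0 equiv), cyclohexane, hν (W lamp), rt → 40 °C
Reagents that add atoms: iodine, II
Why: In this Suárez hypoiodite fragmentation the lactol O–I bond homolyses, β-scission of the alkoxy radical leaves the former lactone carbon on O8 as a formate, and the primary C11 radical is trapped by iodine, with C8 and C9 retained.

**Step 3**
Reactants: 3 iodo formate
Product: 4 [(2R,4aS,8aS)-2,5,5,8a-tetramethyl-1-methylidenedecahydronaphthalen-2-yl] formate (8α-formyloxydrim-9(11)-ene)
Conditions: AgF (3 equiv), pyridine, rt, dark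
Reagents that add atoms: none
Why: Silver-assisted E2 dehydroiodination should remove the only β-hydrogen (H9) to give the exocyclic C9=C11 alkene, while the tertiary formate should survive the anhydrous, weakly basic medium.

**Step 4**
Reactants: 5 methacrolein; 6 triethyl 4-phosphonocrotonate
Product: 7 ethyl (2E,4E)-6-methylhepta-2,4,6-trienoate
Conditions: 6, LiHMDS (1.05 equiv), THF, −78 °C; 5, −78 → 0 °C
Reagents that add atoms: none
Why: In this vinylogous Horner–Wadsworth–Emmons olefination the stabilised phosphonate anion reacts at its phosphorus-bearing carbon and should give the new (4E)-alkene, with the (2E)-alkene of 6 retained.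

**Step 5**
Reactants: 7 trienoate
Product: 8 ethyl (3S,4E)-3-[dimethyl(phenyl)silyl]-6-methylhepta-4,6-dienoate
Conditions: PhMe2Si–B(pin) (1.2 equiv), chiral imidazolinium salt (5.5 mol %), CuCl (5 mol %), NaOt-Bu (11 mol %), MeOH (2 equiv), THF, −78 → −40 °C
Reagents that add atoms: (dimethylphenylsilyl)boronic acid pinacol ester, CC1(C)OB(OC1(C)C)[Si](C)(C)c1ccccc1
Why: In this NHC–Cu-catalysed enantioselective conjugate silyl transfer the Cu–Si species should add across the carbonyl-adjacent C2=C3 alkene (1,4-addition, by analogy with acyclic dienoates), the chiral ligand sets the silicon-bearing C3 (= C16) by face selection, and MeOH protonates the copper enolate.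

**Step 6**
Reactants: 8 β-silyl ester
Product: 9 ethyl (2S,3R,4E)-3-[dimethyl(phenyl)silyl]-2,6-dimethylhepta-4,6-dienoate
Conditions: LDA (1.15 equiv), THF, −78 °C; MeI (3 equiv), −78 → −30 °C
Reagents that add atoms: iodomethane, CI
Why: In this anti-selective alkylation of a β-silyl ester enolate, the H-eclipsed conformer presents one face blocked by silicon, so MeI should enter anti to Si and set C2 (= C17) as S; the C3 descriptor changes from S to R by CIP priority only.

**Step 7**
Reactants: 9 methylated silyl ester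
Product: 10 (2S,3R,4E)-3-[dimethyl(phenyl)silyl]-2,6-dimethylhepta-4,6-dienoic acid
Conditions: LiOH·H2O (4 equiv), THF/MeOH/H2O 3:1:1, 40 °C; 1 M HCl to pH 3, 0 °C
Reagents that add atoms: lithium hydroxide, [Li+].[OH-]
Why: Saponification (BAc2) should proceed without epimerisation because C2 is not yet allylic (the alkene is γ,δ), and the allylsilane is stable to aqueous base.

**Step 8**
Reactants: 4 allylic formate; 10 silane acid
Product: 13 (2R,3E,5E)-2,6-dimethyl-8-[(4aS,8aS)-2,5,5,8a-tetramethyl-3,4,4a,5,6,7,8,8a-octahydronaphthalen-1-yl]octa-3,5-dienoic acid, via silyl ester of the silane acid 11 (not isolated), via silyl ester of the target 12 (not isolated)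
Conditions: 10 (1.3 equiv), (Me3Si)2NH (0.6 equiv per 10), CH2Cl2, 40 °C, then evaporation; 4 (1.0 equiv), 2,6-di-tert-butyl-4-methylpyridine (0.4 equiv), TMSOTf (0.3 equiv), CH2Cl2, −78 → −45 °C; pH 5 citrate buffer, 0 °C
Reagents that add atoms: hexamethyldisilazane, C[Si](C)(C)N[Si](C)(C)C (supplies the Me3Si group of intermediates 11 and 12 only; no reagent atom remains in 13)
Why: Proposed new method: a vinylogous Hosomi–Sakurai (SE2″) allyl–pentadienyl union, closest to the known Lewis-acid allylation of allylic esters with allylsilanes, the ε-selective reactions of 2,4-pentadienylsilanes with carbon electrophiles and the C11 Friedel–Crafts arylation of this drimenyl cation, in which silyl triflate ionises 4 to the C8–C9–C11 allyl cation, the terminal CH2 (C12) of the diene in 11 attacks C11, and the resulting C13–C15 allyl cation β to silicon expels PhMe2Si+ (which carries the chain on as silyl triflate) to give 12, hydrolysed to 13 on work-up. No ring is closed and no stereocentre is created: C17 from step 6 is untouched and becomes allylic only here under non-basic conditions, while the silicon-bearing C16 is consumed. At the cation, C11 is primary and unhindered whereas C8 is tertiary, C11 attack gives the tetrasubstituted C8=C9 alkene, and any O-capture by formate or silyl ester only returns allylic esters that re-ionise, so both allylic isomers converge on one cation. At the silane, attack at C12 gives a tertiary silicon-stabilised allyl cation, whereas attack at C14 would give only a secondary one. The s-trans C12=C13–C14=C15 conformer should fix 13E and the H-eclipsed allylsilane conformer (A1,3 strain) should fix 15E. The hindered pyridine and low temperature are there to suppress protodesilylation and acid-induced cyclisation of the 1,5-diene.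

**Compound list**
1 | (+)-sclareolide | CC1(C)CCC[C@@]2(C)[C@H]1CC[C@@]1(C)OC(=O)C[C@H]21 | starting material
2 | sclareolide lactol (anomer mixture) | CC1(C)CCC[C@@]2(C)[C@H]1CC[C@@]1(C)OC(O)C[C@H]21 | intermediate
3 | 8α-formyloxy-11-iododrimane | CC1(C)CCC[C@@]2(C)[C@H]1CC[C@@](C)(OC=O)[C@@H]2CI | intermediate
4 | 8α-formyloxydrim-9(11)-ene | CC1(C)CCC[C@@]2(C)[C@H]1CC[C@@](C)(OC=O)C2=C | intermediate
5 | methacrolein | CC(=C)C=O | starting material
6 | triethyl 4-phosphonocrotonate | CCOC(=O)/C=C/CP(=O)(OCC)OCC | starting material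
7 | ethyl (2E,4E)-6-methylhepta-2,4,6-trienoate | C=C(C)/C=C/C=C/C(=O)OCC | intermediate
8 | ethyl (3S,4E)-3-[dimethyl(phenyl)silyl]-6-methylhepta-4,6-dienoate | C=C(C)/C=C/[C@@H]([Si](C)(C)c1ccccc1)CC(=O)OCC | intermediate
9 | ethyl (2S,3R,4E)-3-[dimethyl(phenyl)silyl]-2,6-dimethylhepta-4,6-dienoate | C=C(C)/C=C/[C@@H]([Si](C)(C)c1ccccc1)[C@@H](C)C(=O)OCC | intermediate
10 | (2S,3R,4E)-3-[dimethyl(phenyl)silyl]-2,6-dimethylhepta-4,6-dienoic acid | C=C(C)/C=C/[C@@H]([Si](C)(C)c1ccccc1)[C@@H](C)C(=O)O | intermediate
11 | trimethylsilyl ester of 10 | C=C(C)/C=C/[C@@H]([Si](C)(C)c1ccccc1)[C@@H](C)C(=O)O[Si](C)(C)C | intermediate (not isolated)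
12 | trimethylsilyl ester of 13 | CC1=C(CC/C(C)=C/C=C/[C@@H](C)C(=O)O[Si](C)(C)C)[C@@]2(C)CCCC(C)(C)[C@@H]2CC1 | intermediate (not isolated)
13 | (2R,3E,5E)-2,6-dimethyl-8-[(4aS,8aS)-2,5,5,8a-tetramethyl-3,4,4a,5,6,7,8,8a-octahydronaphthalen-1-yl]octa-3,5-dienoic acid | CC1=C(CC/C(C)=C/C=C/[C@@H](C)C(=O)O)[C@@]2(C)CCCC(C)(C)[C@@H]2CC1 | target

**Totals**
Total step count: 8. Longest linear sequence: 5 (steps 4–8 from methacrolein); the drimane arm is 4 steps (1, 2, 3, 8).

**Steps most likely to fail**

Step 8 (proposed new method). The allyl cation may be lost by proton loss to drimadienes, the silane may be protodesilylated before C–C bond formation, capture may occur at C14, or alkene geometry may leak. The fallback uses known allyl sulfone alkylation and desulfonylation; it sets out from 4 and 9 and returns at 13. TMSBr (CH2Cl2, −40 °C) should convert 4 by ionisation and recombination at the primary terminus into 11-bromodrim-8-ene F1, and PhSO2Na in DMF should give drim-8-en-11-yl phenyl sulfone F2. Ester 9 is bromodesilylated with NBS (SE2″, CH2Cl2, −78 °C) to the dienyl bromide ethyl (2R,3E,5E)-7-bromo-2,6-dimethylhepta-3,5-dienoate F3. Lithiated F2 (n-BuLi, THF, −78 °C) is alkylated with F3 to the coupled sulfone ester F4 (epimers at the sulfonyl carbon). Me3SnOH (DCE, 70 °C) should give the sulfone acid F5, and PdCl2(dppp)/LiBHEt3 (THF, 0 °C) should remove the sulfonyl group with hydride delivery to the less substituted allyl terminus to give 13.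

Step 5. Silyl transfer may occur at the δ- or ζ-position (1,6- or 1,8-addition), or facial discrimination may be insufficient. The fallback forms the C3–C4 bond of 8 instead of the C–Si bond, on an acceptor with only one alkene; it sets out from 5 and returns at 8. A boron-Wittig reaction of 5 with lithiated bis(pinacolato)borylmethane (LiTMP, THF, −78 °C → rt) should give the (E)-dienylboronate 4,4,5,5-tetramethyl-2-[(1E)-3-methylbuta-1,3-dien-1-yl]-1,3,2-dioxaborolane F6. Ethyl (E)-3-[dimethyl(phenyl)silyl]prop-2-enoate F7 is made by silylcupration of ethyl propiolate. A Hayashi–Miyaura Rh(I)/chiral diene-catalysed asymmetric 1,4-addition of F6 to F7 (aq. KOH, dioxane, 50 °C) should then give 8 with the silicon-bearing centre set by the ligand.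

Step 6. Facial selectivity of the enolate methylation (anti versus syn to silicon) may be insufficient, which would erode C17. The fallback adds auxiliary control; it sets out from 8 and returns at 10. Saponification of 8 gives (3S,4E)-3-[dimethyl(phenyl)silyl]-6-methylhepta-4,6-dienoic acid F8. Its pivaloyl mixed anhydride acylates lithiated (R)-4-benzyloxazolidin-2-one to the imide (4R)-4-benzyl-3-[(3S,4E)-3-[dimethyl(phenyl)silyl]-6-methylhepta-4,6-dienoyl]-1,3-oxazolidin-2-one F9. Evans alkylation (NaHMDS, MeI, THF, −78 °C) should methylate the Z-enolate opposite the benzyl group, matched with silicon control, to the (2S,3R)-methylated imide F10. LiOH/H2O2 (THF/H2O, 0 °C) should release 10.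

**Further compounds**
F1 | step 8 | (4aS,8aS)-1-(bromomethyl)-2,5,5,8a-tetramethyl-3,4,4a,5,6,7,8,8a-octahydronaphthalene (11-bromodrim-8-ene) | CC1=C(CBr)[C@@]2(C)CCCC(C)(C)[C@@H]2CC1
F2 | step 8 | drim-8-en-11-yl phenyl sulfone | CC1=C(CS(=O)(=O)c2ccccc2)[C@@]2(C)CCCC(C)(C)[C@@H]2CC1
F3 | step 8 | ethyl (2R,3E,5E)-7-bromo-2,6-dimethylhepta-3,5-dienoate | BrC/C(C)=C/C=C/[C@@H](C)C(=O)OCC
F4 | step 8 | ethyl (2R,3E,5E)-2,6-dimethyl-8-(phenylsulfonyl)-8-[(4aS,8aS)-2,5,5,8a-tetramethyl-3,4,4a,5,6,7,8,8a-octahydronaphthalen-1-yl]octa-3,5-dienoate (C8 epimers) | CC1=C(C(C/C(C)=C/C=C/[C@@H](C)C(=O)OCC)S(=O)(=O)c2ccccc2)[C@@]2(C)CCCC(C)(C)[C@@H]2CC1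
F5 | step 8 | (2R,3E,5E)-2,6-dimethyl-8-(phenylsulfonyl)-8-[(4aS,8aS)-2,5,5,8a-tetramethyl-3,4,4a,5,6,7,8,8a-octahydronaphthalen-1-yl]octa-3,5-dienoic acid (C8 epimers) | CC1=C(C(C/C(C)=C/C=C/[C@@H](C)C(=O)O)S(=O)(=O)c2ccccc2)[C@@]2(C)CCCC(C)(C)[C@@H]2CC1
F6 | step 5 | 4,4,5,5-tetramethyl-2-[(1E)-3-methylbuta-1,3-dien-1-yl]-1,3,2-dioxaborolane | C=C(C)/C=C/B1OC(C)(C)C(C)(C)O1
F7 | step 5 | ethyl (E)-3-[dimethyl(phenyl)silyl]prop-2-enoate | CCOC(=O)/C=C/[Si](C)(C)c1ccccc1
F8 | step 6 | (3S,4E)-3-[dimethyl(phenyl)silyl]-6-methylhepta-4,6-dienoic acid | C=C(C)/C=C/[C@@H]([Si](C)(C)c1ccccc1)CC(=O)O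
F9 | step 6 | (4R)-4-benzyl-3-[(3S,4E)-3-[dimethyl(phenyl)silyl]-6-methylhepta-4,6-dienoyl]-1,3-oxazolidin-2-one | C=C(C)/C=C/[C@@H]([Si](C)(C)c1ccccc1)CC(=O)N1[C@H](Cc2ccccc2)COC1=O
F10 | step 6 | (4R)-4-benzyl-3-[(2S,3R,4E)-3-[dimethyl(phenyl)silyl]-2,6-dimethylhepta-4,6-dienoyl]-1,3-oxazolidin-2-one | C=C(C)/C=C/[C@@H]([Si](C)(C)c1ccccc1)[C@@H](C)C(=O)N1[C@H](Cc2ccccc2)COC1=O
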